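My unit was the turnover: one turnover of the second phase means ln cZ has dropped by one. I counted how many the flask gets in its time and how many its L needs.

| flask | L | Z | remark | time | volume of the second phase over the first |
|---|---|---|---|---|---|
| birch | 12 mM | 11 mM | run made earlier |  |  |
| cedar | 12 mM | 43 mM | run made earlier |  |  |
| oak | 24 mM | 21.6 mM | run made earlier |  |  |
| flask | 12 mM | 21.6 mM |  | 80 min | 1.0 |

| run | time / min | E / % | X / % |
|---|---|---|---|
| birch | 8.00 | 10 | 0 |
| birch | 12.0 | 19 | 1 |
| birch | 20.0 | 29 | 2 |
| birch | 25.0 | 32 | 0 |
| birch | 40.0 | 41 | 7 |
| birch | 60.0 | 50 | 17 |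
| birch | 90.0 | 63 | 26 |
| cedar | 15.0 | 72 | 15 |
| cedar | 30.0 | 94 | 54 |
| cedar | 40.0 | 99 | 59 |
| cedar | 60.0 | 96 | 59 |
| cedar | 80.0 | 97 | 63 |
| cedar | 90.0 | 97 | 60 |
| oak | 8.00 | 16 | 0 |
| oak | 25.0 | 32 | 9 |
| oak | 40.0 | 44 | 23 |
| oak | 60.0 | 56 | 37 |
| oak | 90.0 | 66 | 45 |

(readings scatter by 2 percentage points)

- percentages count the L that a species holds: one D counts as two
- E is meant together with its X
- in the second phase: Z; everything else is in the first
- charges count per volume of the first phase; a concentration in a rate is the amount of a species over the volume of its own phase; every rate counts per litre of the first phase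
- solid, in amounts per volume of the solution: X
- the numbers in the tables scatter with a standard deviation of 2 percentage points
- reactions considered so far: L + Q -> E; X <-> E; L + E -> D; Q <-> Z
- the earlier runs hold the two phases in the same ratio of volumes as the flask asked about

* E and X together at 80 min, in percent of the L charged
* concentration of E in solution at 80 min, in percent of saturation

Taking each L as one Z spent, I read the turnover rate s from oak's last reading as 0.0147 min⁻¹. Cedar's first reading, at another cL and cZ, gave 0.0150 min⁻¹, which I read as a rate-limiting passage of Z into Q. So the flask gets 1.17 turnovers and needs 0.811. Their ratio is the turnover margin 1.45, the turnovers available over those needed. Taken plainly, the count meets the need at 55.2 min.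

That was the weak link, since it holds the pace steady down to the last L. Cedar tested it: it needs 0.327 turnovers, so it reaches the same margin at 32.3 min, and its nearest reading, at 30.0 min, shows 94%. I committed to about that for the flask. E minus X in cedar's last reading was 4.44 mM, which I took as saturation. The 11.3 mM of E I counted on for the flask was more than that, so I expected crystals and a solution near saturation.

The forecast stood lower, at 93% (87% to 97%), with 102% (95% to 115%) of saturation: “the solution sits just above saturation”.

The flask gave 91.6% and 104%, both inside the forecast's ranges.

    L + Q → E (k = 2.58 L mol⁻¹ s⁻¹)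
    X ⇌ E, rate k2*(cs2 - [E]) while solid is left; crystals form when [E] > cs2 (solubility = 4.00 mM, k = 0.00231 s⁻¹)
    L + E → D (k = 0.00676 L mol⁻¹ s⁻¹)
    Q ⇌ Z, rate k4*([Q] - [Z]/K4) per volume of the first phase (partition coefficient = 21.4, kL = 0.00874 s⁻¹)

With a turnover margin of 1.45, the flask held E and X at 91.6% through two things acting together, the reaction of L + E to D and the pace of the passage of Z into Q: with that reaction struck out the flask gave 98.0%, and without that pace it gave 96.2%. The neighbour flask charged with 4.8 mM of L counted a margin of 4.67 and gave 97.8%, with D at 2.16%.

Readings and results were computed from invented constants; noise was put on by code.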